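Readings and results come from a simulation with constants of no real substance.

The constants of these steps are not given to you, so start from what the charge tells you about the catalyst. Here is the flask, with the earlier runs and the questions.

| setting | oak | elm | flask |
|---|---|---|---|
| starting material | 0.20 M | 0.20 M | 0.20 M |
| second substrate | 1 equiv | 1 equiv | 1.00 equiv |
| protic impurity | 0.10 M | 0.067 M | 0.100 M |
| free catalyst | 0.2 mol% | 0.2 mol% | 0.2 mol% |
| stray impurity | 84 µM | 84 µM | 84 µM |
| temperature | 0 °C | −15 °C | 0 °C |
| remark | the very flask that is asked about, followed so far | run made earlier |  |
| time |  |  | 8.0 h |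

| run | time / h | target / % | starting material / % |
|---|---|---|---|
| oak | 0.833 | 21.4 | 77.3 |
| oak | 1.50 | 32.7 | 66.8 |
| oak | 2.50 | 42.5 | 59.1 |
| oak | 3.00 | 44.4 | 55.5 |
| oak | 4.00 | 48.2 | 51.8 |
| oak | 5.00 | 48.4 | 51.4 |
| elm | 0.500 | 2.6 | 97.5 |
| elm | 0.833 | 2.7 | 97.2 |
| elm | 1.33 | 3.7 | 95.2 |
| elm | 3.00 | 8.3 | 91.3 |
| elm | 4.00 | 10.3 | 89.4 |
| elm | 6.00 | 13.9 | 85.9 |

(scatter of a reading: 0.5 percentage points)

- removed target is counted in
- the earlier runs were read with a standard deviation of 0.5 percentage points
- additions bring no volume worth counting

- midnight: at 8.0 h raise the temperature by 15 K, then wait 15 h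
- autumn: at 8.0 h take out 90 % of the target then present, then wait 15 h
- noon: at 8.0 h add free catalyst, 50.0 % of the amount charged, then wait 15 h
- winter: change nothing and wait 15 h more

- target, in percent of the starting material first charged, at 8.0 h
- what to do for the largest gain in target; "none" if nothing gains more than 2 percentage points (midnight / autumn / noon / winter / none)
- target present, with what was taken out counted in, in percent of the starting material first charged, after midnight
- target present, with what was taken out counted in, in percent of the starting material first charged, after noon

In the oak run, c(starting material) reads 51.8 % and then 51.4 %, a step less than the scatter of 0.5 percentage points. So oak has nearly stopped with starting material still there. I read that as catalyst dying, and I reckon as follows.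

Suppose the stray impurity is the fast step, taking one catalyst each at the very start. What it leaves free is the live catalyst:

c(free catalyst) charged = 400 µM

live = charged − c(stray impurity) = 316 µM

At one temperature I take the fall of starting material as pseudo-first-order in c(starting material), with a rate proportional to live catalyst. Then each live catalyst buys a fixed fall in ln c(starting material) before it dies:

reach = ln(c at start / c left) / live = 2.11 /mM

This reach is the fall in ln c(starting material) per unit of live catalyst, read from oak. Waiting, warming or taking target out adds no live catalyst, so I expect target at 8.0 h a little above the last reading of 48.4 %, and I choose noon. The catalyst charged is more than the stray impurity, so my supposition leaves none of that impurity to meet noon's dose, and I count the dose in full. Noon's dose is: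

added = 200 µM

fall = reach × added = 0.421

target after noon = 1 − (last oak reading of starting material) × exp(−fall) = 66.3 %

The weak link is the supposition about the stray impurity. If it took no catalyst at all, the whole charge counts as live and noon gives 63.1 %. So I commit to 66.3 %, with that as my low end.

The forecast, made from the same runs, says “This points to catalyst dying”. It gives 49.5 % (48.5 % to 50.5 %) for now, noon as best, 50.5 % after midnight, and 61 % (54 % to 65 %) after noon. That last value is lower than both of mine.

The flask gives 51.2 % at 8.0 h, 51.5 % after midnight, and 69.2 % after noon.

    catalyst intermediate A → free catalyst + target (k = 6.70 /min, Ea = 75.0 kJ/mol)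
    starting material + free catalyst ⇌ catalyst intermediate A (K = 6.50 /M, k = 730 /M/min, Ea = 42.0 kJ/mol, ΔH = 37.0 kJ/mol)
    second substrate + protic impurity → quenched substrate (k = 0.0730 /M/min, Ea = 63.0 kJ/mol)
    second substrate + free catalyst ⇌ catalyst intermediate B (K = 1500 /M, k = 64.0 /M/min, Ea = 43.0 kJ/mol, ΔH = 29.0 kJ/mol)
    catalyst intermediate B → free catalyst + second product (k = 180 /min, Ea = 53.0 kJ/mol)
    free catalyst → spent catalyst B (k = 0.0180 /min, Ea = 90.0 kJ/mol)
    free catalyst + stray impurity → spent catalyst A (k = 2300 /M/min, Ea = 45.0 kJ/mol)
    (constants at 0 °C)

At 8.00 h the stray impurity stands at 0 % of its charge, and spent catalyst A holds 21.0 % of the catalyst charged. Counting as starting material what target doesn't hold, noon's dose in this flask shows a reach of 2.30 /mM, against the 2.11 /mM read from oak. Now put the reach to a neighbour flask charged with 0.12 M of starting material. Its live catalyst is 156 µM, so it should leave 72.0 % of its starting material and make 28.0 % target. That neighbour flask gave 29.9 %.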